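## The problem

The target is a germacrane: a ten-membered carbocycle (ring carbons C1 to C10, methyl groups on C4 and C10, isopropyl on C7). It carries an E trisubstituted alkene C1=C10, a trans epoxide C4–C5, a 3,4,5-trimethoxybenzoate on C6 and a free hydroxyl on C8. Five contiguous stereocentres, C4 to C8 (4R,5R,6S,7R,8R), sit on a flexible medium ring, so each needs a control element that can be named. Only C8 has to be set from outside: C8 can direct C7 through the enolate of a C6 ketone, and C7 and C8 then bias the ring in which C4/C5 and C6 are set. Closing a ten-membered ring end to end works against entropy and transannular strain and would have to preserve the E alkene. The groups are fragile together: the epoxide and the C1=C10 bond cyclise across the ring under acid, 1,5-dienes of this skeleton undergo Cope rearrangement on heating, a C8 oxygen β to a C6 carbonyl can be eliminated, and the C6 ester can migrate to a free C8 hydroxyl under base. The feature that opens the route is that the C6 oxygen lies four atoms from the C1=C10 alkene along C6–C7–C8–C9–C10=C1. Read backwards, the ring is the [3,3] product of a 1,2-dialkenylcyclohexenol in which C1–C6 is a ring bond and C8–C9 is still open, and that cyclohexenol is a 1,2-adduct of a limonene-derived enone.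

## Retrosynthesis

**23 to 22.** The O–CH2Ar bond of a 4-methoxybenzyl ether on the C8 oxygen is cut last. Keeping C8 masked until the end keeps the two oxygens distinguishable and rules out acyl migration from C6. A silyl ether would need fluoride, which is basic enough to move the ester; the benzyl-type ether comes off under neutral oxidative conditions. The forward step must spare the epoxide, the alkene and the electron-rich benzoate.

**22 to 20 and 21.** The C6–O bond of the ester is cut with inversion, leading to the C6-epimeric epoxy alcohol 20 and commercial acid 21. Cutting the acyl–oxygen bond instead (acylation with retention) would need the 6S alcohol, and every control element available in the reduction of 19 points to the other epimer. The forward step is a Mitsunobu displacement at a hindered carbinol, and it must not disturb the neighbouring epoxide.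

**20 to 19.** The C6–H bond is cut, giving epoxy ketone 19. The ketone is what the key step leaves at C6, so no extra oxidation-state change is needed. The forward reduction has to be selective in one sense; chelation to the epoxide oxygen and to the C8 ether oxygen supplies it.

**19 to 18.** Both C–O bonds of the epoxide are cut, giving E enone 18. A nucleophilic oxidant is chosen over a peracid because only the conjugated C4=C5 bond is electron-poor; a peracid would attack C1=C10 first. The forward step must choose one face of the enone, and only ring conformation can decide that.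

**18 to 17 to 15.** No skeletal bond is cut. The ring expansion necessarily delivers C4=C5 with the Z geometry of the cyclohexene, whereas the trans epoxide needs E. A stepwise epoxidation of the Z enone might rotate to the trans product, but ten-membered Z enones are known to close with retention, so the geometry is corrected explicitly. Conjugate stannylation (15 to 17) and oxidative destannylation (17 to 18) do this without touching C7 or C8.

**15 to 12 (key).** C8–C9 is cut and C1–C6 is re-formed, which contracts the ten-membered ring to cyclohexenol 12. This trades a medium-ring closure for a ring expansion that needs no dilution, and it turns five ring stereocentres into two on a six-membered ring, both derived from one terpene centre. The forward [3,3] shift must run through a single chair so that the (1R,6R) configuration of 12 becomes 8R and C1=C10 becomes E. The enol ether must be E for two reasons. It places the ether oxygen pseudo-equatorial. It also means that C9 enters C8 from the inner face while the proton enters C7 from the outer face, which gives the 7,8-anti relation of the target. A Z ether would come from a more robust, oxygen-chelated alkenyllithium, but the same course would give the 8-epimer.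

**12 to 2 and 10.** The C6–C7 bond is cut, giving enone 2 and alkenyl iodide 10. This is the only bond that joins two fragments. The alkenyl metal must keep its geometry, must add 1,2 to an enolisable enone, and must approach trans to the isopropenyl group. With lithium trans to the ether oxygen it can expel alkoxide, so it has to be made and used at very low temperature.

**2 to 1.** One allylic C–H pair of (S)-limonene 1 is exchanged for the carbonyl. The S terpene is required: its stereocentre becomes 6R in 2, 1R,6R in 12 and 8R in 15.

**10 to 8 to 6 to 5 to 3 and 4.** The E geometry of 10 is traced to a syn addition of H–Zr across ynol ether 8, the one route found in which mechanism sets the geometry; eliminations to the bromo enol ether would favour the unwanted isomer. The alkyne is cut back to α-alkoxy ketone 6 (enol triflate elimination), the ketone to Weinreb amide 5 and an isopropyl Grignard reagent, and 5 to alcohol 3 and chloroamide 4.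

## Roads not taken

**Alternative 1:** The cut is C9–C10. The open-chain N-acyloxyphthalimide A2, which carries the E iodoalkene at C10, would be reduced at a cathode with NiCl2·6H2O and 2,2′-bipyridine. Loss of CO2 gives the C9 radical, the alkenylnickel species formed from the C–I bond captures it, and reductive elimination closes the ring to silyl ether A1, one deprotection from 23. Its merit is that C4 to C8, the epoxide and the ester would all be installed in an open chain by reagent control, and the E alkene is fixed before closure. In stereochemical security this is better than the chosen plan, which relies on substrate control in a medium ring for C4/C5 and C6. Its weak points are the end-to-end closure of a ten-membered ring (dilution, premature reduction of the radical, dimerisation), an epoxide and a β-silyloxy radical under low-valent nickel, and the long linear assembly of A2. The chosen plan sets against this a ring formed by expansion in seven steps from a terpene, with the alkene geometry and C8 fixed by one chair.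

**Alternative 2:** The cut is C6–C7, made through a ring contraction. The thirteen-membered diallyl ether A4 (C6–O–C12) would be lithiated at C6 with s-BuLi; a [2,3] shift forms C6–C7, breaks O–C12 and gives the ten-membered diol derivative A3 with the C7 isopropenyl group. A thirteen-membered ether is easier to close than a ten-membered carbocycle, two adjacent centres form in one concerted step, the 4E alkene is present from the start, and the free C6 hydroxyl could direct the epoxidation and be acylated with retention. On alkene geometry and on C6 this road is better than the chosen one, which must isomerise an enone and invert a carbinol. Against it stand the competition between the two allylic α-oxygen positions (C6 and C12) for lithiation, a C6/C7 relation that depends on an uncertain transition-state fold, the need to hydrogenate the isopropenyl group next to two ring alkenes, and the length of the route to A4, whose C8 centre must be made separately. The chosen plan answers with step economy and a single chiral-pool source of absolute configuration.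

**Alternative 3:** The cut is C2–C3. The open-chain allyl sulfone A6 would be deprotonated next to sulfur with KN(SiMe3)2 at high dilution, and the carbanion would displace the C3 allylic bromide to give the ring sulfone A5. This is a proven type of macrocyclisation, the bond forms far from the stereocentres, both alkenes are E beforehand, and the C6 to C8 triad can be built with reagent control and orthogonal protection; in these respects it is at least as sound as the chosen plan. Its costs are α versus γ alkylation of the ambident sulfone anion and SN2 versus SN2′ attack on the bromide, dilution for a ten-membered ring, and a reductive desulfonylation that can move double bonds. The epoxide and the ester would still have to be introduced after closure, so the face of C4=C5 remains a question there as well. The chosen plan is shorter and avoids sulfone removal and protecting-group exchange, but it pays for this with the geometry correction of steps 8 and 9.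

Key step: step 7

Assumption: the 4,5-epoxide is trans (C3 and C6 on opposite sides), as the SMILES requires, so an E-derived epoxide must be delivered; Me3SnLi and Zn(BH4)2 are taken as separately prepared stock solutions.

## Route

Step 1
Reactants: 1 (S)-limonene
Product: 2 (6R)-3-methyl-6-(prop-1-en-2-yl)cyclohex-2-en-1-one
Conditions: Cr(CO)6 (cat.), t-BuOOH, MeCN, reflux
Reagents that add atoms: tert-butyl hydroperoxide, CC(C)(C)OO
Why: Chromium-catalysed allylic oxidation should convert the ring methylene next to the less substituted alkene carbon into the ketone, with carvone (attack at the other allylic methylene) as the by-product to be separated. No stereocentre is formed, and the neutral medium should leave the centre next to the new carbonyl untouched.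

Step 2
Reactants: 3 4-methoxybenzyl alcohol; 4 2-chloro-N-methoxy-N-methylacetamide
Product: 5 N-methoxy-2-[(4-methoxybenzyl)oxy]-N-methylacetamide
Conditions: NaH, Bu4NI (cat.), THF, 0 to 25 °C
Reagents that add atoms: none
Why: Williamson etherification: the sodium alkoxide of 3 displaces the activated primary chloride of 4, and the N-methoxy-N-methylamide resists attack at its carbonyl group.

Step 3
Reactants: 5 N-methoxy-2-[(4-methoxybenzyl)oxy]-N-methylacetamide
Product: 6 1-[(4-methoxybenzyl)oxy]-3-methylbutan-2-one
Conditions: i-PrMgCl, THF, −20 to 0 °C; aq NH4Cl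
Reagents that add atoms: isopropylmagnesium chloride, CC(C)[Mg]Cl
Why: Weinreb ketone synthesis: the chelated tetrahedral adduct stops the Grignard reagent after one addition and releases the ketone on work-up.

Step 4
Reactants: 6 1-[(4-methoxybenzyl)oxy]-3-methylbutan-2-one
Product: 8 4-methoxybenzyl 3-methylbut-1-yn-1-yl ether, via Z enol triflate 7 (not isolated)
Conditions: LiN(SiMe3)2, PhN(SO2CF3)2, THF, −78 °C; then KOC(CH3)3, −78 to −40 °C
Reagents that add atoms: none
Why: Lithium chelation between the enolate and ether oxygens gives the Z enolate at the alkoxy-bearing methylene (the hindered isopropyl methine is not deprotonated), and triflation gives 7 with the vinyl hydrogen trans to the triflate, so tert-butoxide can effect anti elimination to the ynol ether. Ynol ether 8 is kept cold and used at once, because benzylic alkynyl ethers rearrange on warming.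

Step 5
Reactants: 8 4-methoxybenzyl 3-methylbut-1-yn-1-yl ether
Product: 10 (E)-2-iodo-1-[(4-methoxybenzyl)oxy]-3-methylbut-1-ene, via alkenylzirconocene chloride 9 (not isolated)
Conditions: Cp2Zr(H)Cl, THF, 0 to 20 °C; then I2, 0 °C
Reagents that add atoms: iodine, II
Why: Hydrozirconation is a syn addition in which hydride goes to the oxygen-bearing, electrophilic alkyne carbon and zirconium to the isopropyl-bearing carbon, so zirconium in 9 is trans to the ether oxygen. Iodinolysis of the C–Zr bond with retention then gives the E iodide with geometry set by mechanism.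

Step 6
Reactants: 10 (E)-2-iodo-1-[(4-methoxybenzyl)oxy]-3-methylbut-1-ene; 2 (6R)-3-methyl-6-(prop-1-en-2-yl)cyclohex-2-en-1-one
Product: 12 (1R,6R)-1-{(1E)-1-[(4-methoxybenzyl)oxy]-3-methylbut-1-en-2-yl}-3-methyl-6-(prop-1-en-2-yl)cyclohex-2-en-1-ol, via alkenyllithium 11 (not isolated)
Conditions: t-BuLi (2 equiv), Et2O, −100 °C; transfer onto 2, CeCl3, THF, −78 °C; aq NH4Cl
Reagents that add atoms: none
Why: Iodine–lithium exchange with retention gives 11, which is used within minutes at −100 °C because lithium trans to the ether oxygen can expel alkoxide. Cerium-assisted 1,2-addition to the enolisable enone then occurs on the face opposite the neighbouring isopropenyl group, which sets the carbinol centre (1R) and places the two alkenyl groups trans.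

Step 7
Reactants: 12 (1R,6R)-1-{(1E)-1-[(4-methoxybenzyl)oxy]-3-methylbut-1-en-2-yl}-3-methyl-6-(prop-1-en-2-yl)cyclohex-2-en-1-ol
Product: 15 (7R,8R)-7-isopropyl-8-[(4-methoxybenzyl)oxy]-4,10-dimethylcyclodeca-1(10)E,4Z-dien-6-one, via potassium alkoxide 13 (not isolated), via potassium enolate 14 (not isolated)
Conditions: KH, 18-crown-6, THF, 0 to 20 °C; then AcOH, THF, −78 °C
Reagents that add atoms: none
Why: Deprotonation gives alkoxide 13, whose C6–O− group weakens the allylic C1–C6 bond so that the [3,3] shift through C8=C7–C6–C1–C10=C9 should run near room temperature; the closest known reaction type is the anionic oxy-Cope ring expansion of trans-1,2-dialkenylcyclohexanols to cyclodec-5-enones. The ten-membered ring is not closed end to end: it arises by four-carbon expansion of the six-membered ring as C8–C9 forms and C1–C6 breaks within one chair array, so no dilution is needed. The trans relation of the two alkenyl groups admits only the chair in which the ring bonds C6–C5 and C1–C2 are both pseudo-equatorial, which fixes the new C1=C10 bond as E and leaves C4=C5 Z. C8 is set by chirality transfer: the E enol ether holds the benzyloxy group pseudo-equatorial, C9 can reach only one face of C8, and the (1R,6R) configuration of 12 becomes 8R. C7 is set on quenching: C9 entered C8 from the inner face, the proton reaches C7 of enolate 14 from the outer face, and this anti addition across the former E enol ether gives the 7,8-anti (7R) relation of the target; the tetrasubstituted enolate unit should not swivel through the ring before the cold acid quench. The step needs chair over boat (a boat would give the opposite configuration at C8) and survival of the β-alkoxy enolate. The ring fusion secures the first; for the second, the nascent C8–O bond lies near the enolate plane while C8–C9 is the bond aligned with the π system, and short reaction time and a cold quench add to this.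

Step 8
Reactants: 15 (7R,8R)-7-isopropyl-8-[(4-methoxybenzyl)oxy]-4,10-dimethylcyclodeca-1(10)E,4Z-dien-6-one
Product: 17 (7R,8R)-7-isopropyl-8-[(4-methoxybenzyl)oxy]-4,10-dimethyl-4-(trimethylstannyl)cyclodec-1(10)E-en-6-one, via lithium enolate 16 (not isolated)
Conditions: Me3SnLi, THF, −78 °C; aq NH4Cl
Reagents that add atoms: trimethylstannyllithium, [Li][Sn](C)(C)C
Why: Conjugate addition of the soft stannyl anion to the β,β-disubstituted Z enone gives the C5 enolate 16, which cannot expel the C8 ether oxygen and is protonated on work-up. The new centre at C4 is left undefined because it returns to sp2 in step 9, and C7 is not touched.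

Step 9
Reactants: 17 (7R,8R)-7-isopropyl-8-[(4-methoxybenzyl)oxy]-4,10-dimethyl-4-(trimethylstannyl)cyclodec-1(10)E-en-6-one
Product: 18 (7R,8R)-7-isopropyl-8-[(4-methoxybenzyl)oxy]-4,10-dimethylcyclodeca-1(10)E,4E-dien-6-one
Conditions: CrO3·2C5H5N, CH2Cl2, 0 °C
Reagents that add atoms: none
Why: Oxidative destannylation of a β-stannyl ketone regenerates the enone, and the double bond should re-form under kinetic control from the extended conformer with C3 and C6 anti; this is the known way to turn the Z enone of an oxy-Cope-derived cyclodecadienone into the E enone. The product is kept cold because the E,E 1,5-diene can undergo Cope rearrangement.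

Step 10
Reactants: 18 (7R,8R)-7-isopropyl-8-[(4-methoxybenzyl)oxy]-4,10-dimethylcyclodeca-1(10)E,4E-dien-6-one
Product: 19 (4R,5S,7R,8R)-4,5-epoxy-7-isopropyl-8-[(4-methoxybenzyl)oxy]-4,10-dimethylcyclodec-1(10)E-en-6-one
Conditions: t-BuOOH, PhCH2NMe3OH (cat.), THF, 0 °C
Reagents that add atoms: tert-butyl hydroperoxide, CC(C)(C)OO
Why: Nucleophilic (Weitz–Scheffer) epoxidation touches only the electron-poor C4=C5 bond and, starting from the E enone, should close to the trans epoxy ketone. The peroxide is expected on the outer face of the enone in the crossed ring conformation with the C7 isopropyl group pseudo-equatorial, which gives the epoxide configuration of the target; the base is kept catalytic to spare the β-alkoxy ketone.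

Step 11
Reactants: 19 (4R,5S,7R,8R)-4,5-epoxy-7-isopropyl-8-[(4-methoxybenzyl)oxy]-4,10-dimethylcyclodec-1(10)E-en-6-one
Product: 20 (4R,5R,6R,7S,8R)-4,5-epoxy-7-isopropyl-8-[(4-methoxybenzyl)oxy]-4,10-dimethylcyclodec-1(10)E-en-6-ol
Conditions: Zn(BH4)2, Et2O, −20 °C; aq NH4Cl
Reagents that add atoms: none
Why: Zinc borohydride reduces α,β-epoxy ketones through a chelate between the carbonyl and epoxide oxygens to the anti (erythro) epoxy alcohol. Chelation to the C8 ether oxygen (1,3-syn) and outer-face attack on the ring point the same way, so the C6 epimer of the target series is expected as the main product.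

Step 12
Reactants: 20 (4R,5R,6R,7S,8R)-4,5-epoxy-7-isopropyl-8-[(4-methoxybenzyl)oxy]-4,10-dimethylcyclodec-1(10)E-en-6-ol; 21 3,4,5-trimethoxybenzoic acid
Product: 22 (4R,5R,6S,7R,8R)-4,5-epoxy-7-isopropyl-8-[(4-methoxybenzyl)oxy]-4,10-dimethylcyclodec-1(10)E-en-6-yl 3,4,5-trimethoxybenzoate
Conditions: PPh3, diisopropyl azodicarboxylate, toluene, 0 to 25 °C
Reagents that add atoms: none
Why: Mitsunobu esterification: the alkoxyphosphonium salt of 20 is displaced by the carboxylate of 21 with inversion at C6, which turns the anti epoxy alcohol into the syn 6S ester of the target. The epoxide, the benzyl-type ether and the alkene are inert to the neutral redox couple.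

Step 13
Reactants: 22 (4R,5R,6S,7R,8R)-4,5-epoxy-7-isopropyl-8-[(4-methoxybenzyl)oxy]-4,10-dimethylcyclodec-1(10)E-en-6-yl 3,4,5-trimethoxybenzoate
Product: 23 (4R,5R,6S,7R,8R)-4,5-epoxy-8-hydroxy-7-isopropyl-4,10-dimethylcyclodec-1(10)E-en-6-yl 3,4,5-trimethoxybenzoate
Conditions: 2,3-dichloro-5,6-dicyano-1,4-benzoquinone (DDQ), CH2Cl2, pH 7 buffer, 0 °C
Reagents that add atoms: none
Why: Oxidative removal of the 4-methoxybenzyl ether by hydride abstraction and hydrolysis of the oxocarbenium ion. The buffered medium protects the acid-sensitive epoxide–alkene pair, and the ester-bearing aromatic ring is too electron-poor to be oxidised.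

## Compound list

Ring compounds 14 to 23 are named with the germacrane locants defined in The problem.

1 | (S)-limonene, (4S)-1-methyl-4-(prop-1-en-2-yl)cyclohex-1-ene | CC1=CC[C@@H](C(C)=C)CC1 | starting material
2 | (6R)-3-methyl-6-(prop-1-en-2-yl)cyclohex-2-en-1-one ((R)-isopiperitenone) | CC1=CC(=O)[C@@H](C(C)=C)CC1 | intermediate
3 | 4-methoxybenzyl alcohol | COc1ccc(CO)cc1 | starting material
4 | 2-chloro-N-methoxy-N-methylacetamide | CON(C)C(=O)CCl | starting material
5 | N-methoxy-2-[(4-methoxybenzyl)oxy]-N-methylacetamide | CON(C)C(=O)COCc1ccc(OC)cc1 | intermediate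
6 | 1-[(4-methoxybenzyl)oxy]-3-methylbutan-2-one | CC(C)C(=O)COCc1ccc(OC)cc1 | intermediate
7 | (Z)-1-[(4-methoxybenzyl)oxy]-3-methylbut-1-en-2-yl trifluoromethanesulfonate | CC(C)/C(OS(=O)(=O)C(F)(F)F)=C/OCc1ccc(OC)cc1 | intermediate (not isolated)
8 | 4-methoxybenzyl 3-methylbut-1-yn-1-yl ether | CC(C)C#COCc1ccc(OC)cc1 | intermediate
9 | chlorobis(cyclopentadienyl)[(E)-1-[(4-methoxybenzyl)oxy]-3-methylbut-1-en-2-yl]zirconium, zirconium trans to oxygen | CC(C)/C(=C\OCc1ccc(OC)cc1)[Zr](Cl)(C1C=CC=C1)C1C=CC=C1 | intermediate (not isolated)
10 | (E)-2-iodo-1-[(4-methoxybenzyl)oxy]-3-methylbut-1-ene | CC(C)/C(I)=C\OCc1ccc(OC)cc1 | intermediate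
11 | {1-[(4-methoxybenzyl)oxy]-3-methylbut-1-en-2-yl}lithium, lithium trans to oxygen | CC(C)/C([Li])=C\OCc1ccc(OC)cc1 | intermediate (not isolated)
12 | (1R,6R)-1-{(1E)-1-[(4-methoxybenzyl)oxy]-3-methylbut-1-en-2-yl}-3-methyl-6-(prop-1-en-2-yl)cyclohex-2-en-1-ol | CC1=C[C@](O)(/C(C(C)C)=C/OCc2ccc(OC)cc2)[C@@H](C(C)=C)CC1 | intermediate
13 | potassium alkoxide of 12 | CC1=C[C@]([O-])(/C(C(C)C)=C/OCc2ccc(OC)cc2)[C@@H](C(C)=C)CC1.[K+] | intermediate (not isolated)
14 | potassium C6 enolate of 15 (8R; C6=C7 with C5 trans to C8) | C1/C(C)=C\C([O-])=C(C(C)C)\[C@H](OCc2ccc(OC)cc2)C/C(C)=C/C1.[K+] | intermediate (not isolated)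
15 | (7R,8R)-7-isopropyl-8-[(4-methoxybenzyl)oxy]-4,10-dimethylcyclodeca-1(10)E,4Z-dien-6-one | C1/C(C)=C\C(=O)[C@H](C(C)C)[C@H](OCc2ccc(OC)cc2)C/C(C)=C/C1 | intermediate
16 | lithium C5 enolate of 17 (C4 undefined) | C1C(C)([Sn](C)(C)C)C=C([O-])[C@H](C(C)C)[C@H](OCc2ccc(OC)cc2)C/C(C)=C/C1.[Li+] | intermediate (not isolated)
17 | (7R,8R)-7-isopropyl-8-[(4-methoxybenzyl)oxy]-4,10-dimethyl-4-(trimethylstannyl)cyclodec-1(10)E-en-6-one (C4 undefined) | C1C(C)([Sn](C)(C)C)CC(=O)[C@H](C(C)C)[C@H](OCc2ccc(OC)cc2)C/C(C)=C/C1 | intermediate
18 | (7R,8R)-7-isopropyl-8-[(4-methoxybenzyl)oxy]-4,10-dimethylcyclodeca-1(10)E,4E-dien-6-one | C1/C(C)=C/C(=O)[C@H](C(C)C)[C@H](OCc2ccc(OC)cc2)C/C(C)=C/C1 | intermediate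
19 | (4R,5S,7R,8R)-4,5-epoxy-7-isopropyl-8-[(4-methoxybenzyl)oxy]-4,10-dimethylcyclodec-1(10)E-en-6-one | O=C2[C@H](C(C)C)[C@H](OCc1ccc(OC)cc1)C/C(C)=C/CC[C@@]3(C)O[C@H]23 | intermediate
20 | (4R,5R,6R,7S,8R)-4,5-epoxy-7-isopropyl-8-[(4-methoxybenzyl)oxy]-4,10-dimethylcyclodec-1(10)E-en-6-ol | O[C@@H]2[C@H](C(C)C)[C@H](OCc1ccc(OC)cc1)C/C(C)=C/CC[C@@]3(C)O[C@H]23 | intermediate
21 | 3,4,5-trimethoxybenzoic acid | COc1cc(C(=O)O)cc(OC)c1OC | starting material
22 | (4R,5R,6S,7R,8R)-4,5-epoxy-7-isopropyl-8-[(4-methoxybenzyl)oxy]-4,10-dimethylcyclodec-1(10)E-en-6-yl 3,4,5-trimethoxybenzoate | COc1cc(C(=O)O[C@H]2[C@H](C(C)C)[C@H](OCc4ccc(OC)cc4)C/C(C)=C/CC[C@@]3(C)O[C@H]23)cc(OC)c1OC | intermediate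
23 | (4R,5R,6S,7R,8R)-4,5-epoxy-8-hydroxy-7-isopropyl-4,10-dimethylcyclodec-1(10)E-en-6-yl 3,4,5-trimethoxybenzoate | COc1cc(C(=O)O[C@H]2[C@H](C(C)C)[C@H](O)C/C(C)=C/CC[C@@]3(C)O[C@H]23)cc(OC)c1OC | target

## Step count and least certain steps

Total step count: 13. Longest linear sequence: 12 steps (steps 2 to 13, from 3 and 4).

**Step 7 (key step).** The most likely failure is loss of the C8 ether oxygen from enolate 14 by β-elimination if the rearrangement is slow enough for the ring to twist the C8–O bond into alignment with the enolate. A second possible failure is leakage through a boat array, which would lower the enantiomeric purity at C8. The fallback avoids the enolate altogether. It sets out from 12, which is silylated (N-(trimethylsilyl)imidazole) to the trimethylsilyl ether F1. F1 is heated in toluene in a sealed vessel (thermal siloxy-Cope shift through the same chair) to give the C6 silyl enol ether F2. Buffered hydrolysis (KF, MeOH, pH 7) of F2, with the proton again arriving from the outer face, returns to the route at 15. Its cost is the heat, which the 1,5-diene of the product tolerates only for a short time.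

**Step 6.** Anti elimination of lithium 4-methoxybenzyl oxide from 11 (lithium and oxygen are trans) may outrun the addition, and the basic reagent may enolise 2. The fallback uses no alkenyllithium. It sets out from 8 and 2: hydrozirconation of 8 gives 9, which is transmetalated with Me2Zn to the alkenyl(methyl)zinc F3. F3 is added to 2 in the presence of Ti(OiPr)4 and a bis(sulfonamide) diol ligand chosen to match the inherent facial bias of the ketone. This comes back to the route at 12.

**Step 5.** Zirconium may be delivered to the oxygen-bearing carbon if steric control overrides the polarisation of the ynol ether, and 8 may be lost by sigmatropic rearrangement on warming. The fallback sets out from 3 and gives up mechanistic control of geometry in favour of separation. Isovaleraldehyde F4 is acetalised with 3 (pyridinium 4-toluenesulfonate) to the bis-ether acetal F5. One alkoxy group is eliminated (Me3SiOSO2CF3, i-Pr2NEt) to give the enol ether F6. Bromination at −78 °C to the dibromide F7 and dehydrobromination with 1,8-diazabicyclo[5.4.0]undec-7-ene give the bromo enol ethers, from which the E bromide F8 is separated. F8 takes the place of 10 in step 6 and the route is rejoined at 12.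

**Step 9.** The double bond may re-form with the Z geometry or out of conjugation (towards C3 or the C4 methyl group), and the chromium reagent may oxidise the benzylic ether. The fallback sets out from 15 and uses a syn elimination instead. Conjugate addition of sodium benzeneselenolate ((PhSe)2, NaBH4, EtOH) gives the β-phenylselanyl ketone F9. Oxidation with H2O2 in the presence of pyridine at 0 °C gives the selenoxide, which eliminates towards C5 and returns to the route at 18.

**Step 10.** The peroxide may attack the other face of the enone, since only the ring conformation decides, and the base may trigger β-elimination of the C8 ether through the C7 enolate. The fallback lets the C6 hydroxyl deliver the epoxide and sets out from 18: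
- Zn(BH4)2 reduction (chelation to the C8 ether oxygen) gives the allylic alcohol F10.
- Mitsunobu reaction with 4-nitrobenzoic acid gives the inverted ester F11.
- Methanolysis (K2CO3, MeOH) gives the allylic alcohol F12.
- VO(acac)2 and t-BuOOH epoxidise C4=C5 syn to the hydroxyl, under allylic 1,3-strain control, to the epoxy alcohol F13.
- Acylation with 3,4,5-trimethoxybenzoyl chloride and 4-(dimethylamino)pyridine comes back to the route at 22.

**Step 12.** Displacement at the hindered C6 carbinol, flanked by the epoxide and the isopropyl-bearing carbon, may be slow with an acid of only moderate acidity, so that elimination or recovered 20 results. The fallback sets out from 20 and separates inversion from acylation. Mitsunobu reaction with the more acidic 4-nitrobenzoic acid gives the inverted ester F14. Methanolysis (K2CO3, MeOH) gives the epoxy alcohol F13. Acylation with 3,4,5-trimethoxybenzoyl chloride and 4-(dimethylamino)pyridine returns to the route at 22. The same acylation applies if step 11 should deliver the 6S alcohol directly.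

## Further compounds

F1 | step 7 | trimethylsilyl ether of 12, (1R,6R) | CC1=C[C@](O[Si](C)(C)C)(/C(C(C)C)=C/OCc2ccc(OC)cc2)[C@@H](C(C)=C)CC1
F2 | step 7 | C6 trimethylsilyl enol ether of 15 (8R; C6=C7 with C5 trans to C8) | C1/C(C)=C\C(O[Si](C)(C)C)=C(C(C)C)\[C@H](OCc2ccc(OC)cc2)C/C(C)=C/C1
F3 | step 6 | methyl{1-[(4-methoxybenzyl)oxy]-3-methylbut-1-en-2-yl}zinc, zinc trans to oxygen | CC(C)/C([Zn]C)=C\OCc1ccc(OC)cc1
F4 | step 5 | isovaleraldehyde (3-methylbutanal) | CC(C)CC=O
F5 | step 5 | 1,1-bis[(4-methoxybenzyl)oxy]-3-methylbutane | CC(C)CC(OCc1ccc(OC)cc1)OCc1ccc(OC)cc1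
F6 | step 5 | 1-[(4-methoxybenzyl)oxy]-3-methylbut-1-ene (E/Z mixture) | CC(C)C=COCc1ccc(OC)cc1
F7 | step 5 | 1,2-dibromo-1-[(4-methoxybenzyl)oxy]-3-methylbutane (diastereomer mixture) | CC(C)C(Br)C(Br)OCc1ccc(OC)cc1
F8 | step 5 | (E)-2-bromo-1-[(4-methoxybenzyl)oxy]-3-methylbut-1-ene | CC(C)/C(Br)=C\OCc1ccc(OC)cc1
F9 | step 9 | (7R,8R)-7-isopropyl-8-[(4-methoxybenzyl)oxy]-4,10-dimethyl-4-(phenylselanyl)cyclodec-1(10)E-en-6-one (C4 undefined) | C1C(C)([Se]c2ccccc2)CC(=O)[C@H](C(C)C)[C@H](OCc3ccc(OC)cc3)C/C(C)=C/C1
F10 | step 10 | (6S,7S,8R)-7-isopropyl-8-[(4-methoxybenzyl)oxy]-4,10-dimethylcyclodeca-1(10)E,4E-dien-6-ol | C1/C(C)=C/[C@H](O)[C@H](C(C)C)[C@H](OCc2ccc(OC)cc2)C/C(C)=C/C1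
F11 | step 10 | (6R,7R,8R)-7-isopropyl-8-[(4-methoxybenzyl)oxy]-4,10-dimethylcyclodeca-1(10)E,4E-dien-6-yl 4-nitrobenzoate | C1/C(C)=C/[C@@H](OC(=O)c2ccc(cc2)[N+](=O)[O-])[C@H](C(C)C)[C@H](OCc3ccc(OC)cc3)C/C(C)=C/C1
F12 | step 10 | (6R,7S,8R)-7-isopropyl-8-[(4-methoxybenzyl)oxy]-4,10-dimethylcyclodeca-1(10)E,4E-dien-6-ol | C1/C(C)=C/[C@@H](O)[C@H](C(C)C)[C@H](OCc2ccc(OC)cc2)C/C(C)=C/C1
F13 | step 10 | (4R,5R,6S,7S,8R)-4,5-epoxy-7-isopropyl-8-[(4-methoxybenzyl)oxy]-4,10-dimethylcyclodec-1(10)E-en-6-ol (C6 epimer of 20) | O[C@H]2[C@H](C(C)C)[C@H](OCc1ccc(OC)cc1)C/C(C)=C/CC[C@@]3(C)O[C@H]23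
F14 | step 12 | (4R,5R,6S,7R,8R)-4,5-epoxy-7-isopropyl-8-[(4-methoxybenzyl)oxy]-4,10-dimethylcyclodec-1(10)E-en-6-yl 4-nitrobenzoate | O=C(O[C@H]2[C@H](C(C)C)[C@H](OCc1ccc(OC)cc1)C/C(C)=C/CC[C@@]3(C)O[C@H]23)c4ccc(cc4)[N+](=O)[O-]
A1 | alternative 1 | 8-O-(tert-butyldimethylsilyl) ether of 23 | COc1cc(C(=O)O[C@H]2[C@H](C(C)C)[C@H](O[Si](C)(C)C(C)(C)C)C/C(C)=C/CC[C@@]3(C)O[C@H]23)cc(OC)c1OC
A2 | alternative 1 | open-chain precursor of A1: N-hydroxyphthalimide ester of the acid bearing C9, with the (E)-iodoalkene at C10 | COc1cc(C(=O)O[C@@H]([C@H](C(C)C)[C@H](O[Si](C)(C)C(C)(C)C)CC(=O)ON2C(=O)c4ccccc4C2=O)[C@H]3O[C@]3(C)CC/C=C(/I)C)cc(OC)c1OC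
A3 | alternative 2 | (1(10)E,4E)-8-[(tert-butyldimethylsilyl)oxy]-4,10-dimethyl-7-(prop-1-en-2-yl)cyclodeca-1(10),4-dien-6-ol | C1/C(C)=C/[C@@H](O)[C@H](C(C)=C)[C@H](O[Si](C)(C)C(C)(C)C)C/C(C)=C/C1
A4 | alternative 2 | thirteen-membered diallyl ether (C6–O–C12) with three E alkenes and the C8 silyl ether, precursor of A3 | O1C/C(C)=C/[C@H](O[Si](C)(C)C(C)(C)C)C/C(C)=C/CC/C(C)=C/C1
A5 | alternative 3 | (1(10)E,4E)-8-[(tert-butyldimethylsilyl)oxy]-7-isopropyl-6-[(4-methoxybenzyl)oxy]-4,10-dimethyl-2-(phenylsulfonyl)cyclodeca-1(10),4-diene (mixture at C2) | C1/C(C)=C/[C@@H](OCc2ccc(OC)cc2)[C@H](C(C)C)[C@H](O[Si](C)(C)C(C)(C)C)C/C(C)=C/C1S(=O)(=O)c1ccccc1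
A6 | alternative 3 | open-chain precursor of A5: C3 allylic bromide with the C2 phenyl sulfone | BrC/C(C)=C/[C@@H](OCc1ccc(OC)cc1)[C@H](C(C)C)[C@H](O[Si](C)(C)C(C)(C)C)C/C(C)=C/CS(=O)(=O)c1ccccc1
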